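**Plan**
- Retrosynthesis: the two formyl groups and the two O-methyl groups are removed from the arene; the cyclohexene C=C is traced back to a ketone through its enol triflate; the bond from the spiro carbon to its ring CH2 and the ring-fusion bond between the O–CH carbon and the methyl-bearing quaternary carbon are then cut together; finally the enol ether C–O bond, the carbinol C–C bond and the aryl ketone are cut.
- Enabling feature: the isobutyl-bearing benzylic carbon (C-9′) sits on a 2,4,6-trioxygenated ring and can carry a cation. Its neighbour C-9a′, with its methyl group and the C-1′H2–C-2′H2 arm, is an opened 1-methylcyclopropyl group. The spiro carbon C-3′ is the β-carbon of an aryl enol ether O–C-3a′H=C.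
- Forward: aryl cyclopropyl ketone, then carbinol; (−)-menthone, then formyl ketone, then enol tosylate; the two are joined as an aryl enol ether; one acid-triggered cascade closes a nine-membered ring and stitches it across to give the cyclopentane and pyran rings; the cyclohexene alkene, the formyl groups and the free phenols follow.
- Stereochemistry: the methyl-bearing carbon of (−)-menthone is the only source. It directs attack at the spiro carbon anti to the axial methyl group, the E-enol ether fixes the O–CH carbon, the enforced cis ring fusion fixes the quaternary methyl carbon, and hydride delivery from the convex face fixes the isobutyl carbon.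

Key step: step 7

Remark: the carbinol carbon of 6 and 11 is used as a mixture because it is ionised in step 7; the isopropyl-bearing carbon is drawn with the menthone configuration although it may epimerise, because it becomes trigonal in step 8.

**Route**

Step 1
Reactants: 1 1,3,5-trimethoxybenzene; 2 1-methylcyclopropane-1-carbonyl chloride
Product: 3 (1-methylcyclopropyl)(2,4,6-trimethoxyphenyl)methanone
Conditions: Bi(OTf)3 (5 mol %), CH2Cl2, 0 °C to rt
Reagents that add atoms: none
Why: Friedel–Crafts acylation of the threefold-symmetric, highly activated arene can give only one ketone, and the catalytic triflate avoids a stoichiometric Lewis acid that could open the cyclopropane.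

Step 2
Reactants: 3 (1-methylcyclopropyl)(2,4,6-trimethoxyphenyl)methanone
Product: 4 (2-hydroxy-4,6-dimethoxyphenyl)(1-methylcyclopropyl)methanone
Conditions: BCl3 (1.2 equiv), CH2Cl2, −78 to 0 °C; H2O
Reagents that add atoms: none
Why: Chelation-assisted ether cleavage, in which BCl3 binds the carbonyl oxygen and removes one of the two equivalent ortho methyl groups, the boron chelate then protecting the product from a second cleavage at low temperature.

Step 3
Reactants: 4 (2-hydroxy-4,6-dimethoxyphenyl)(1-methylcyclopropyl)methanone; 5 isobutylmagnesium bromide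
Product: 6 2-[1-hydroxy-3-methyl-1-(1-methylcyclopropyl)butyl]-3,5-dimethoxyphenol (racemic)
Conditions: i-BuMgBr (3 equiv), LaCl3·2LiCl (30 mol %), THF, 0 °C; aq. NH4Cl
Reagents that add atoms: none
Why: Chelation-assisted Grignard 1,2-addition to the non-enolisable ortho-hydroxyaryl ketone, the lanthanum salt favouring addition over β-hydride reduction; the new carbinol centre is racemic and is ionised in step 7.

Step 4
Reactants: 7 (−)-menthone; 8 ethyl formate
Product: 9 (2Z,3R,6S)-2-(hydroxymethylidene)-3-methyl-6-(propan-2-yl)cyclohexan-1-one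
Conditions: NaH, EtOH (cat.), Et2O, 0 °C to rt; aq. HCl
Reagents that add atoms: none
Why: Crossed Claisen condensation (formylation) at the only α-methylene group, driven by formation of the stabilised sodium enolate; the methyl-bearing stereocentre is not touched.

Step 5
Reactants: 9 (2Z,3R,6S)-2-(hydroxymethylidene)-3-methyl-6-(propan-2-yl)cyclohexan-1-one
Product: 10 [(E)-[(3S,6R)-6-methyl-2-oxo-3-(propan-2-yl)cyclohexylidene]methyl] 4-methylbenzenesulfonate
Conditions: TsCl, Et3N, DMAP (cat.), CH2Cl2, 0 °C
Reagents that add atoms: 4-methylbenzenesulfonyl chloride, Cc1ccc(cc1)S(Cl)(=O)=O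
Why: O-Sulfonylation of the enol of the β-keto aldehyde gives a β-sulfonyloxy enone, a vinylogous mixed anhydride ready for addition–elimination.

Step 6
Reactants: 6 2-[1-hydroxy-3-methyl-1-(1-methylcyclopropyl)butyl]-3,5-dimethoxyphenol; 10 enol tosylate of formyl menthone
Product: 11 (2E,3R,6S)-2-({2-[1-hydroxy-3-methyl-1-(1-methylcyclopropyl)butyl]-3,5-dimethoxyphenoxy}methylidene)-3-methyl-6-(propan-2-yl)cyclohexan-1-one (both carbinol epimers)
Conditions: Cs2CO3, MeCN, rt
Reagents that add atoms: none
Why: Conjugate addition–elimination (vinylogous acyl substitution) by the caesium phenoxide, the tertiary alcohol being too hindered and too weakly acidic to compete; the thermodynamically preferred E-enol ether is expected.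

Step 7
Reactants: 11 aryl enol ether carbinol
Product: 13 (1S,3S,3a'R,6R,9'R,9a'S)-6',8'-dimethoxy-6,9a'-dimethyl-9'-(2-methylpropyl)-3-(propan-2-yl)-1',2',9',9a'-tetrahydro-3a'H-spiro[cyclohexane-1,3'-cyclopenta[b]chromen]-2-one, via 9'-(2-methylpropylidene) spiro ketone 12 (not isolated)
Conditions: Tf2NH (10 mol %), 4 Å MS, CH2Cl2, −60 to −20 °C; then Et3SiH, CF3CO2H, −20 to 0 °C
Reagents that add atoms: none
Why: Proposed new method: acid ionises the tertiary benzylic alcohol to a cyclopropylcarbinyl cation strongly stabilised by the 2,4,6-trioxygenated ring, the α-carbon of the vinylogous ester (the future spiro carbon) opens the cyclopropane at a methylene carbon, and the aryloxocarbenium ion so formed is attacked by the new electron-rich tetrasubstituted styrene to give a chroman-4-yl cation, which triethylsilane reduces (through alkene 12 if it loses a proton first). The closest known reaction types are the Julia cyclopropylcarbinyl-to-homoallyl opening of aryl cyclopropyl carbinols by external nucleophiles, the (3+2) annulation of donor–acceptor cyclopropanes with enol ethers, and Prins closure of 2-alkenylphenol-derived oxocarbenium ions followed by ionic hydrogenation; what is new is their intramolecular union with a cation in the role of the acceptor. The first bond closes a nine-membered ring containing a Z-styrene (the CH2CH2 arm ends cis to the aryl group because the cation is bisected), and the second bond is a transannular closure, 5-exo for the cyclopentane and 6-endo for the pyran, that can only give the cis-fused rings. The spiro carbon should be attacked anti to the ring methyl group, which allylic 1,3-strain with the E-aryloxy group holds axial; the O–CH carbon keeps the enol ether geometry because closure should outrun rotation; the methyl-bearing quaternary carbon follows from the cis fusion; and hydride should arrive at the isobutyl carbon from the convex face, syn to the angular methyl group. The step needs attack at the cyclopropane methylene and not at the hindered cationic carbon, which would join two fully substituted carbons; this is secured by sterics, by relief of ring strain and by the in-plane vinyloxy group lying behind the C–C bond that breaks, while triflimide and molecular sieves keep counter-ion and water from opening the ring instead.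

Step 8
Reactants: 13 dimethoxy spiro chroman ketone
Product: 14 (1S,3a'R,6R,9'R,9a'S)-6',8'-dimethoxy-6,9a'-dimethyl-9'-(2-methylpropyl)-3-(propan-2-yl)-1',2',9',9a'-tetrahydro-3a'H-spiro[cyclohex-2-ene-1,3'-cyclopenta[b]chromen]-2-yl trifluoromethanesulfonate
Conditions: KN(SiMe3)2, THF, −78 °C; PhNTf2, −78 to 0 °C
Reagents that add atoms: N-phenylbis(trifluoromethanesulfonimide), O=S(=O)(N(c1ccccc1)S(=O)(=O)C(F)(F)F)C(F)(F)F
Why: Enol triflate formation from the potassium enolate, which can form only toward the isopropyl-bearing carbon because the other α-carbon is the quaternary spiro centre.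

Step 9
Reactants: 14 enol triflate
Product: 15 (1R,3a'R,6R,9'R,9a'S)-6',8'-dimethoxy-6,9a'-dimethyl-9'-(2-methylpropyl)-3-(propan-2-yl)-1',2',9',9a'-tetrahydro-3a'H-spiro[cyclohex-2-ene-1,3'-cyclopenta[b]chromene]
Conditions: Pd(OAc)2 (cat.), PPh3, HCO2H, n-Bu3N, DMF, 60 °C
Reagents that add atoms: none
Why: Palladium-catalysed reduction of the vinyl triflate by formate (oxidative addition, decarboxylation of formate to a hydride, reductive elimination) should give the trisubstituted alkene regiospecifically.

Step 10
Reactants: 15 dimethoxy spiro chroman alkene; 16 dichloromethyl methyl ether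
Product: 17 (1R,3a'R,6R,9'R,9a'S)-6',8'-dimethoxy-6,9a'-dimethyl-9'-(2-methylpropyl)-3-(propan-2-yl)-1',2',9',9a'-tetrahydro-3a'H-spiro[cyclohex-2-ene-1,3'-cyclopenta[b]chromene]-5',7'-dicarbaldehyde
Conditions: TiCl4, CH2Cl2, −78 to −20 °C; H2O
Reagents that add atoms: water, O
Why: Twofold Rieche formylation at the two remaining ring positions, each ortho or para to three oxygen substituents; the low temperature is meant to spare the hindered trisubstituted alkene.

Step 11
Reactants: 17 dimethoxy dialdehyde
Product: 18 (1R,3a'R,6R,9'R,9a'S)-6',8'-dihydroxy-6,9a'-dimethyl-9'-(2-methylpropyl)-3-(propan-2-yl)-1',2',9',9a'-tetrahydro-3a'H-spiro[cyclohex-2-ene-1,3'-cyclopenta[b]chromene]-5',7'-dicarbaldehyde (target)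
Conditions: BCl3 (excess), CH2Cl2, −78 to 0 °C; H2O
Reagents that add atoms: none
Why: Chelation-assisted cleavage of both methyl ethers, each ortho to a formyl group, while the hindered secondary chroman ether and all stereocentres should remain untouched.

**Compound list**

1 | 1,3,5-trimethoxybenzene | COc1cc(OC)cc(OC)c1 | starting material
2 | 1-methylcyclopropane-1-carbonyl chloride | CC1(CC1)C(Cl)=O | starting material
3 | (1-methylcyclopropyl)(2,4,6-trimethoxyphenyl)methanone | COc1cc(OC)c(C(=O)C2(C)CC2)c(OC)c1 | intermediate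
4 | (2-hydroxy-4,6-dimethoxyphenyl)(1-methylcyclopropyl)methanone | COc1cc(O)c(C(=O)C2(C)CC2)c(OC)c1 | intermediate
5 | isobutylmagnesium bromide | CC(C)C[Mg]Br | starting material
6 | 2-[1-hydroxy-3-methyl-1-(1-methylcyclopropyl)butyl]-3,5-dimethoxyphenol (racemic) | CC(C)CC(O)(c1c(O)cc(OC)cc1OC)C1(C)CC1 | intermediate
7 | (−)-menthone, (2S,5R)-5-methyl-2-(propan-2-yl)cyclohexan-1-one | C[C@@H]1CC[C@H](C(=O)C1)C(C)C | starting material
8 | ethyl formate | CCOC=O | starting material
9 | (2Z,3R,6S)-2-(hydroxymethylidene)-3-methyl-6-(propan-2-yl)cyclohexan-1-one | O/C=C1\C(=O)[C@H](C(C)C)CC[C@H]1C | intermediate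
10 | [(E)-[(3S,6R)-6-methyl-2-oxo-3-(propan-2-yl)cyclohexylidene]methyl] 4-methylbenzenesulfonate | Cc1ccc(cc1)S(=O)(=O)O/C=C1/C(=O)[C@H](C(C)C)CC[C@H]1C | intermediate
11 | (2E,3R,6S)-2-({2-[1-hydroxy-3-methyl-1-(1-methylcyclopropyl)butyl]-3,5-dimethoxyphenoxy}methylidene)-3-methyl-6-(propan-2-yl)cyclohexan-1-one (both carbinol epimers) | CC(C)CC(O)(c1c(OC)cc(OC)cc1O/C=C1/C(=O)[C@H](C(C)C)CC[C@H]1C)C1(C)CC1 | intermediate
12 | (1S,3S,3a'R,6R,9a'S)-6',8'-dimethoxy-6,9a'-dimethyl-9'-(2-methylpropylidene)-3-(propan-2-yl)-1',2',9',9a'-tetrahydro-3a'H-spiro[cyclohexane-1,3'-cyclopenta[b]chromen]-2-one (alkene geometry open) | CC(C)C=C1c2c(OC)cc(OC)cc2O[C@@H]2[C@@]1(C)CC[C@@]21C(=O)[C@H](C(C)C)CC[C@H]1C | intermediate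
13 | (1S,3S,3a'R,6R,9'R,9a'S)-6',8'-dimethoxy-6,9a'-dimethyl-9'-(2-methylpropyl)-3-(propan-2-yl)-1',2',9',9a'-tetrahydro-3a'H-spiro[cyclohexane-1,3'-cyclopenta[b]chromen]-2-one | CC(C)C[C@H]1c2c(OC)cc(OC)cc2O[C@@H]2[C@@]1(C)CC[C@@]21C(=O)[C@H](C(C)C)CC[C@H]1C | intermediate
14 | (1S,3a'R,6R,9'R,9a'S)-6',8'-dimethoxy-6,9a'-dimethyl-9'-(2-methylpropyl)-3-(propan-2-yl)-1',2',9',9a'-tetrahydro-3a'H-spiro[cyclohex-2-ene-1,3'-cyclopenta[b]chromen]-2-yl trifluoromethanesulfonate | CC(C)C[C@H]1c2c(OC)cc(OC)cc2O[C@@H]2[C@@]1(C)CC[C@@]21C(OS(=O)(=O)C(F)(F)F)=C(C(C)C)CC[C@H]1C | intermediate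
15 | (1R,3a'R,6R,9'R,9a'S)-6',8'-dimethoxy-6,9a'-dimethyl-9'-(2-methylpropyl)-3-(propan-2-yl)-1',2',9',9a'-tetrahydro-3a'H-spiro[cyclohex-2-ene-1,3'-cyclopenta[b]chromene] | CC(C)C[C@H]1c2c(OC)cc(OC)cc2O[C@@H]2[C@@]1(C)CC[C@@]21C=C(C(C)C)CC[C@H]1C | intermediate
16 | dichloromethyl methyl ether | COC(Cl)Cl | starting material
17 | (1R,3a'R,6R,9'R,9a'S)-6',8'-dimethoxy-6,9a'-dimethyl-9'-(2-methylpropyl)-3-(propan-2-yl)-1',2',9',9a'-tetrahydro-3a'H-spiro[cyclohex-2-ene-1,3'-cyclopenta[b]chromene]-5',7'-dicarbaldehyde | CC(C)C[C@H]1c2c(OC)c(C=O)c(OC)c(C=O)c2O[C@@H]2[C@@]1(C)CC[C@@]21C=C(C(C)C)CC[C@H]1C | intermediate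
18 | (1R,3a'R,6R,9'R,9a'S)-6',8'-dihydroxy-6,9a'-dimethyl-9'-(2-methylpropyl)-3-(propan-2-yl)-1',2',9',9a'-tetrahydro-3a'H-spiro[cyclohex-2-ene-1,3'-cyclopenta[b]chromene]-5',7'-dicarbaldehyde | CC(C)C[C@H]1c2c(O)c(C=O)c(O)c(C=O)c2O[C@@H]2[C@@]1(C)CC[C@@]21C=C(C(C)C)CC[C@H]1C | target

**Count and risks**

Total steps: 11. Longest linear sequence: 9 (steps 1, 2, 3, 6, 7, 8, 9, 10, 11).

Steps most likely to fail:

1. Step 7 (proposed new method). The cation may be captured at the carbinyl carbon (a six-membered Prins closure at the wrong carbon) or by water or counter-ion before the weakly nucleophilic vinylogous ester reaches the cyclopropane methylene. Facial selectivity at the spiro carbon may also erode if the remote isopropyl group sits axial. The fallback makes the two bonds one after the other with known reactions; it sets out from 6 and 9 and returns at 13. Compound 6 is opened with MgBr2·OEt2 (cyclopropylcarbinyl-to-homoallyl ring opening by bromide) to (Z)-2-(1-bromo-3,6-dimethylhept-3-en-4-yl)-3,5-dimethoxyphenol F1. The potassium enolate of 9 (t-BuOK, then F1, NaI, DMF) is C-alkylated anti to the ring methyl group to give (1S,3S,6R)-1-[(3Z)-4-(2-hydroxy-4,6-dimethoxyphenyl)-3,6-dimethylhept-3-en-1-yl]-6-methyl-2-oxo-3-(propan-2-yl)cyclohexane-1-carbaldehyde F2. Treatment of F2 with CF3CO2H and Et3SiH should then form the cyclic hemiacetal, ionise it, close the pyran and cyclopentane rings by Prins attack of the styrene, and reduce the benzylic cation to 13.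

2. Step 10. The trisubstituted alkene may be hydrochlorinated or undergo cationic rearrangement under TiCl4, or the second formylation may stall on the deactivated mono-aldehyde. The fallback sets out from 15 and returns at 17. Twofold electrophilic bromination (N-bromosuccinimide, 2 equiv, MeCN, 0 °C) should give (1R,3a'R,6R,9'R,9a'S)-5',7'-dibromo-6',8'-dimethoxy-6,9a'-dimethyl-9'-(2-methylpropyl)-3-(propan-2-yl)-1',2',9',9a'-tetrahydro-3a'H-spiro[cyclohex-2-ene-1,3'-cyclopenta[b]chromene] F3. Double bromine–lithium exchange (t-BuLi, THF, −78 °C) and quenching with DMF then gives 17 without any acid.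

3. Step 3. The branched Grignard reagent may transfer a β-hydride (reduction) or fail to add to the hindered, electron-rich ketone. The fallback reverses the roles of the two carbinol substituents; it sets out from 1 and returns at 6. Acylation of 1 with 3-methylbutanoyl chloride (Bi(OTf)3 cat.) gives 3-methyl-1-(2,4,6-trimethoxyphenyl)butan-1-one F4. BCl3 then gives 1-(2-hydroxy-4,6-dimethoxyphenyl)-3-methylbutan-1-one F5. Addition of (1-methylcyclopropyl)lithium (from 1-bromo-1-methylcyclopropane and t-BuLi) in the presence of CeCl3 then gives 6.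

Further compounds
F1 | step 7 | (Z)-2-(1-bromo-3,6-dimethylhept-3-en-4-yl)-3,5-dimethoxyphenol | CC(C)C/C(=C(\C)CCBr)c1c(O)cc(OC)cc1OC
F2 | step 7 | (1S,3S,6R)-1-[(3Z)-4-(2-hydroxy-4,6-dimethoxyphenyl)-3,6-dimethylhept-3-en-1-yl]-6-methyl-2-oxo-3-(propan-2-yl)cyclohexane-1-carbaldehyde | CC(C)C/C(=C(\C)CC[C@]1(C=O)C(=O)[C@H](C(C)C)CC[C@H]1C)c1c(O)cc(OC)cc1OC
F3 | step 10 | (1R,3a'R,6R,9'R,9a'S)-5',7'-dibromo-6',8'-dimethoxy-6,9a'-dimethyl-9'-(2-methylpropyl)-3-(propan-2-yl)-1',2',9',9a'-tetrahydro-3a'H-spiro[cyclohex-2-ene-1,3'-cyclopenta[b]chromene] | CC(C)C[C@H]1c2c(OC)c(Br)c(OC)c(Br)c2O[C@@H]2[C@@]1(C)CC[C@@]21C=C(C(C)C)CC[C@H]1C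
F4 | step 3 | 3-methyl-1-(2,4,6-trimethoxyphenyl)butan-1-one | CC(C)CC(=O)c1c(OC)cc(OC)cc1OC
F5 | step 3 | 1-(2-hydroxy-4,6-dimethoxyphenyl)-3-methylbutan-1-one | CC(C)CC(=O)c1c(O)cc(OC)cc1OC
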